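**Retrosynthetic overview**

1. Target 22 ⇐ bis-silyl ether 21 ⇐ vinyl alcohol 18 + 3-bromofuran-2(5H)-one 19 (hydroboration, B-alkyl Suzuki–Miyaura; the lactone ring is brought in intact) ⇐ C9 ketone 14 (C17 by formaldehyde aldol at C8, C11 by spiro-epoxide/Meinwald homologation at C9, C12 by Wittig).
2. Ring A ⇐ one-pot union of three components: ketene silyl acetal 2 (C3, C4, C18, C19), (S)-carvone 3 (ring B: C5–C10, C20) and tert-butyl acrylate 4 (C1, C2), by C4–C5 (Mukaiyama–Michael), C10–C1 (Michael) and, as the ring-closing event, C2–C3 (Dieckmann).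
3. Enabling feature: in ring A the C3 hydroxyl and the C19 hydroxymethyl on quaternary C4 are the two carbonyls of a methylmalonate, the quaternary fusion carbon C10 is α to C9 of ring B (a ketone until the side chain is built), and C2 is the α-carbon of an acrylate whose ester is excised after the closure.
4. Ring order: ring B is the carvone ring (its C7 isopropenyl group controls C5 and, through it, C10 and C4, then is cut off by C–C cleavage); ring A is closed in the key step; the butenolide ring arrives last.

Key step: step 2

Remark: labdane numbering is used for all compounds (ring B = C5–C10 also in the monocyclic intermediates); α is the face of the decalin that carries the C20 methyl on C10, β the opposite face; 1, 3, 4 and 19 are taken as commercial.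

**Step 1**
Reactants: 1 dimethyl methylmalonate
Product: 2 ketene silyl acetal of dimethyl methylmalonate
Conditions: Me3SiOTf, Et3N, Et2O, 0 °C → rt
Reagents that add atoms: trimethylsilyl trifluoromethanesulfonate, C[Si](C)(C)OS(=O)(=O)C(F)(F)F
Why: Soft enolisation and O-silylation of the malonate (silyl ketene acetal formation); the fully substituted α-carbon disfavours C-silylation and no stereocentre is formed.

**Step 2**
Reactants: 2 ketene silyl acetal of dimethyl methylmalonate; 3 (S)-(+)-carvone; 4 tert-butyl acrylate
Product: 8 bicyclic β-keto ester (ring A closed; see compound list), via silyl enol ether 5 (not isolated), via potassium ketone enolate 6 (not isolated), via potassium ester enolate 7 (not isolated)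
Conditions: (a) 3, 2 (1.05 equiv), Bu4N[Ph3SiF2] (5 mol %), THF, −78 → −20 °C; (b) KOtBu (1.05 equiv), −20 °C; then 4 (1.05 equiv, slow addition), −78 → 0 °C; AcOH quench
Reagents that add atoms: none
Why: Fluoride activation of 2 triggers a Mukaiyama–Michael addition to the enone β-carbon C5 of 3 with silyl transfer to give 5 (each adduct enolate is silylated by the next molecule of 2, which drains the otherwise reversible addition); KOtBu then unmasks the position-defined C9/C10 enolate 6, which adds to the acrylate (C10–C1), and the ester enolate 7 closes ring A by Dieckmann acylation of C2 on one malonate ester (C2–C3), the β-keto ester enolate of 8 being the thermodynamic sink. The closest known reaction type is the sequential Michael–Michael–ring closure (MIMIRC) annulation of an enolate, a cycloalkenone and an acrylate, combined with fluoride-mediated conjugate addition and enolate trapping of ketene silyl acetals. Ring A closes in a 6-(enolexo)-exo-trig acyl substitution through a chair that is trans-fused to ring B. C5 is set by axial attack on the carvone half-chair anti to the C7 isopropenyl group; C10 is set because A(1,2) strain with the C10 methyl forces the bulky C5 substituent pseudoaxial in 6, so the acrylate enters from the opposite face (C1 trans to C4, hence the trans fusion); C4 is set in the ring closure by selection between the two diastereotopic esters, the chair with the C18 methyl equatorial and the remaining ester (C19) axial avoiding a methyl/methyl 1,3-diaxial contact with C20. The step needs reaction at C10 and not at C8, which the position-specific silyl enol ether 5 secures, and a single acrylate insertion, which slow addition of the bulky tert-butyl ester at low temperature and the fast intramolecular acylation should secure.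

**Step 3**
Reactants: 8 bicyclic β-keto ester
Product: 9 3,9-diketo C19 methyl ester
Conditions: DMSO–H2O (20:1), 140 °C
Reagents that add atoms: none
Why: Thermal dealkoxycarbonylation of the enolisable tert-butyl β-keto ester (loss of tert-butanol via the acylketene, hydration, decarboxylation) removes the activating group at C2; the methyl ester on quaternary C4 has no α-hydrogen and no nucleophilic salt is present, so it stays, and the neutral medium leaves the isopropenyl group untouched.

**Step 4**
Reactants: 9 3,9-diketo C19 methyl ester
Product: 10 3α-hydroxy 9-keto ester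
Conditions: NaBH4 (0.5 equiv), MeOH–CH2Cl2, −40 °C
Reagents that add atoms: none
Why: Chemoselective borohydride reduction: the C3 carbonyl is activated by the adjacent ester and open on its β-face, whereas the C9 carbonyl is screened on the α-face by the C20 methyl and on the β-face by the axial C7 isopropenyl group; axial hydride delivery from the β-face should give the equatorial 3α-alcohol.

**Step 5**
Reactants: 10 3α-hydroxy 9-keto ester
Product: 12 dealkenylated hydroxy keto ester, via α-methoxy hydroperoxide 11 (not isolated)
Conditions: O3, MeOH, −78 °C; then FeSO4·7H2O, PhSH, −78 °C → rt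
Reagents that add atoms: none
Why: Hydrodealkenylation: Criegee ozonolysis in methanol gives 11, single-electron reduction by divalent iron gives an alkoxy radical whose β-scission expels the secondary C7 radical and methyl acetate, and hydrogen-atom transfer from the thiol leaves C7 as a methylene group; no stereocentre is touched.

**Step 6**
Reactants: 12 dealkenylated hydroxy keto ester
Product: 13 C17 hydroxymethyl ketone
Conditions: LiN(iPr)2 (2.2 equiv), THF, −78 °C; HCHO (gas, from cracked paraformaldehyde), −78 → −40 °C; AcOH quench
Reagents that add atoms: formaldehyde, C=O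
Why: Aldol addition of the lithium enolate to formaldehyde: C8 is the only enolisable position of the C9 ketone (C10 is quaternary), and the electrophile should add to the face away from the 1,3-related axial C20 methyl, placing C17 equatorial (β), which is also the thermodynamically favoured epimer.

**Step 7**
Reactants: 13 C17 hydroxymethyl ketone
Product: 14 3,17-bis(tert-butyldimethylsilyl) ether ketone
Conditions: tBuMe2SiOTf (2.5 equiv), 2,6-lutidine, CH2Cl2, −78 → 0 °C
Reagents that add atoms: tert-butyldimethylsilyl trifluoromethanesulfonate, CC(C)(C)[Si](C)(C)OS(=O)(=O)C(F)(F)F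
Why: Silyl triflate silylation protects the primary C17 and the hindered secondary C3 hydroxyl in one operation and blocks retro-aldol loss of C17.

**Step 8**
Reactants: 14 3,17-bis(tert-butyldimethylsilyl) ether ketone
Product: 15 C9 spiro-epoxide
Conditions: Me3S+ I−, KN(SiMe3)2, THF, −10 °C → rt
Reagents that add atoms: trimethylsulfonium iodide, C[S+](C)C.[I-]
Why: Corey–Chaykovsky epoxidation: the sulfonium methylide adds irreversibly to the C9 carbonyl from the β-face (axial attack anti to the C20 methyl, open now that the isopropenyl group is gone) and the betaine closes to the epoxide; the ester on quaternary C4 is too hindered to react.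

**Step 9**
Reactants: 15 C9 spiro-epoxide
Product: 16 C11 aldehyde
Conditions: BF3·OEt2, CH2Cl2, −78 °C; then DBU (cat.), CH2Cl2, rt
Reagents that add atoms: none
Why: Meinwald rearrangement: Lewis-acid opening of the tertiary C9–O bond with 1,2-hydride shift from C11 anti to the leaving oxygen gives the aldehyde with H9 axial (β) and the formyl group equatorial (α); DBU equilibration through the enol secures this all-equatorial, thermodynamically preferred C9 configuration.

**Step 10**
Reactants: 16 C11 aldehyde
Product: 17 C9 vinyl ester
Conditions: Ph3PCH3Br, KOtBu, THF, 0 °C → rt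
Reagents that add atoms: methyltriphenylphosphonium bromide, C[P+](c1ccccc1)(c1ccccc1)c1ccccc1.[Br-]
Why: Wittig methylenation gives the C11=C12 vinyl group; C9 already has its thermodynamically preferred configuration, so transient enolisation by the ylide is harmless.

**Step 11**
Reactants: 17 C9 vinyl ester
Product: 18 C19 alcohol
Conditions: LiAlH4, THF, 0 → 50 °C; Fieser work-up
Reagents that add atoms: none
Why: Hydride reduction of the hindered axial methyl ester to the C19 primary alcohol; the silyl ethers and the vinyl group are inert to the reagent.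

**Step 12**
Reactants: 18 C19 alcohol; 19 3-bromofuran-2(5H)-one
Product: 21 bis-silyl ether of the target, via B-alkyl-9-BBN borane 20 (not isolated)
Conditions: 9-BBN-H dimer (2.5 equiv B–H), THF, rt; then 19, PdCl2(dppf) (5 mol %), Ph3As, Cs2CO3, DMF–H2O, rt
Reagents that add atoms: none
Why: Anti-Markovnikov hydroboration of the terminal vinyl group (the excess borane covers the free C19 hydroxyl) followed by B-alkyl Suzuki–Miyaura coupling with the α-bromo butenolide under the mild carbonate/arsine conditions known for α-halo enones forms C12–C13; no stereocentre is affected.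

**Step 13**
Reactants: 21 bis-silyl ether of the target
Product: 22 14-deoxy-17-hydroxyandrographolide
Conditions: HF·pyridine, THF–pyridine, 0 °C → rt
Reagents that add atoms: none
Why: Fluoride cleavage of both silyl ethers under mildly acidic conditions that the butenolide tolerates should give the target.

**Compound list**

1 | dimethyl 2-methylpropanedioate (dimethyl methylmalonate) | COC(=O)C(C)C(=O)OC | starting material
2 | methyl 3-methoxy-2-methyl-3-(trimethylsilyloxy)prop-2-enoate (ketene silyl acetal of 1) | COC(=O)C(C)=C(OC)O[Si](C)(C)C | intermediate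
3 | (S)-(+)-carvone | CC1=CC[C@@H](CC1=O)C(C)=C | starting material
4 | tert-butyl acrylate | C=CC(=O)OC(C)(C)C | starting material
5 | silyl enol ether: dimethyl 2-methyl-2-[2-methyl-5-(prop-1-en-2-yl)-3-(trimethylsilyloxy)cyclohex-2-en-1-yl]propanedioate, ring positions 1 and 5 trans (labdane C5 and C7) | CC1=C(O[Si](C)(C)C)C[C@@H](C(C)=C)C[C@@H]1C(C)(C(=O)OC)C(=O)OC | intermediate
6 | potassium C9/C10 enolate derived from 5 | CC1=C([O-])C[C@@H](C(C)=C)C[C@@H]1C(C)(C(=O)OC)C(=O)OC.[K+] | intermediate
7 | potassium tert-butyl ester enolate of the Michael adduct (C10 quaternary; C1 trans to C4) | C[C@]1(CC=C([O-])OC(C)(C)C)C(=O)C[C@@H](C(C)=C)C[C@@H]1C(C)(C(=O)OC)C(=O)OC.[K+] | intermediate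
8 | trans-decalin β-keto ester: 3,9-dioxo; tert-butoxycarbonyl at C2 (epimers, largely enolised); 4β-methyl, 4α-methoxycarbonyl (C19); 5β-H; 10α-methyl; 7β-isopropenyl (axial) | C[C@]1(C(=O)OC)[C@H]2C[C@H](C(C)=C)CC(=O)[C@]2(C)CC(C(=O)OC(C)(C)C)C1=O | intermediate
9 | 3,9-dioxo C19 methyl ester (as 8 without the C2 ester) | C[C@]1(C(=O)OC)[C@H]2C[C@H](C(C)=C)CC(=O)[C@]2(C)CCC1=O | intermediate
10 | 3α-hydroxy-9-oxo C19 methyl ester with 7β-isopropenyl | C[C@]1(C(=O)OC)[C@H]2C[C@H](C(C)=C)CC(=O)[C@]2(C)CC[C@H]1O | intermediate
11 | α-methoxy hydroperoxide at the former isopropenyl carbon on C7 | C[C@]1(C(=O)OC)[C@H]2C[C@H](C(C)(OC)OO)CC(=O)[C@]2(C)CC[C@H]1O | intermediate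
12 | 3α-hydroxy-9-oxo C19 methyl ester (C7 methylene) | C[C@]1(C(=O)OC)[C@H]2CCCC(=O)[C@]2(C)CC[C@H]1O | intermediate
13 | 3α-hydroxy-8β-(hydroxymethyl)-9-oxo C19 methyl ester | C[C@]1(C(=O)OC)[C@H]2CC[C@H](CO)C(=O)[C@]2(C)CC[C@H]1O | intermediate
14 | 3α,17-bis(tert-butyldimethylsilyloxy)-9-oxo C19 methyl ester | C[C@]1(C(=O)OC)[C@H]2CC[C@H](CO[Si](C)(C)C(C)(C)C)C(=O)[C@]2(C)CC[C@H]1O[Si](C)(C)C(C)(C)C | intermediate
15 | C9 spiro-epoxide (C11 β-axial, oxygen α-equatorial) | C[C@]1(C(=O)OC)[C@H]2CC[C@H](CO[Si](C)(C)C(C)(C)C)[C@]3(CO3)[C@]2(C)CC[C@H]1O[Si](C)(C)C(C)(C)C | intermediate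
16 | 9α-formyl (C11 aldehyde), 9β-H bis-silyl ether ester | C[C@]1(C(=O)OC)[C@H]2CC[C@H](CO[Si](C)(C)C(C)(C)C)[C@@H](C=O)[C@]2(C)CC[C@H]1O[Si](C)(C)C(C)(C)C | intermediate
17 | 9α-vinyl bis-silyl ether C19 methyl ester | C[C@]1(C(=O)OC)[C@H]2CC[C@H](CO[Si](C)(C)C(C)(C)C)[C@@H](C=C)[C@]2(C)CC[C@H]1O[Si](C)(C)C(C)(C)C | intermediate
18 | 9α-vinyl bis-silyl ether C19 alcohol | C[C@]1(CO)[C@H]2CC[C@H](CO[Si](C)(C)C(C)(C)C)[C@@H](C=C)[C@]2(C)CC[C@H]1O[Si](C)(C)C(C)(C)C | intermediate
19 | 3-bromofuran-2(5H)-one | O=C1OCC=C1Br | starting material
20 | B-alkyl-9-borabicyclo[3.3.1]nonane (boron on C12) | C[C@]1(CO)[C@H]2CC[C@H](CO[Si](C)(C)C(C)(C)C)[C@@H](CCB3C4CCCC3CCC4)[C@]2(C)CC[C@H]1O[Si](C)(C)C(C)(C)C | intermediate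
21 | 3,17-bis(tert-butyldimethylsilyl) ether of the target | C[C@]1(CO)[C@H]2CC[C@H](CO[Si](C)(C)C(C)(C)C)[C@@H](CCC3=CCOC3=O)[C@]2(C)CC[C@H]1O[Si](C)(C)C(C)(C)C | intermediate
22 | 14-deoxy-17-hydroxyandrographolide | C[C@]1(CO)[C@H]2CC[C@H](CO)[C@@H](CCC3=CCOC3=O)[C@]2(C)CC[C@H]1O | target

**Step count and risks**

Total steps: 13. Longest linear sequence: 13 steps (1 → 22; 12 steps from 3).

Steps most likely to fail:

Step 2. The conjugate addition of the fully substituted donor at the hindered β-carbon may stay incomplete or revert, proton transfer may erode the enolate regiocontrol, and the acrylate may oligomerise before ring closure. The fallback sets out from 3 and comes back at 8, and it assembles the same carbons stepwise with a secondary donor. Base-catalysed Michael addition of dimethyl malonate to 3 (NaOMe cat., MeOH) should give the trans keto diester F1. C-Methylation of its malonate carbon (NaH, MeI, THF) gives the methylated keto diester F2. F2 is then annulated with 4 under equilibrating conditions (KOtBu, tBuOH–THF): alkylation at the more substituted α-carbon C10, as in a Robinson annulation, and Dieckmann closure of the adduct lead to 8.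

Step 8. The ylide may act as a base, so that enolisation toward C8 and β-elimination of the silyloxy group outrun addition to the hindered carbonyl. The fallback sets out from 14 and comes back at 16. Non-basic Takai–Lombardo methylenation (Zn, CH2Br2, TiCl4) gives the 9(11)-exo-methylene compound F3. Hydroboration–oxidation (BH3·SMe2, THF, 0 °C; then NaBO3·4H2O) from the β-face, anti to the C20 methyl, should give the primary C11 alcohol F4 with H9 β. Dess–Martin oxidation of F4 gives 16. This detour also avoids the cationic rearrangement of step 9.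

Step 12. Base-induced degradation of the bromobutenolide (γ-deprotonation, ring opening) and protodeboronation may outrun transmetalation. The fallback sets out from 18 and 19 and comes back at 22; it masks the lactone as an aromatic 2-silyloxyfuran. Treatment of 19 with iPr3SiOTf and Et3N gives 3-bromo-2-(triisopropylsilyloxy)furan F5. B-Alkyl Suzuki–Miyaura coupling of borane 20 (made from 18 as in step 12) with F5 (PdCl2(dppf), K3PO4, DMF–THF, 60 °C) gives the silyloxyfuran F6. HF·pyridine then cleaves all three silyl groups, and protonation of the furanolate at C5 gives the conjugated butenolide, that is 22.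

**Further compounds**

F1 | step 2 | dimethyl 2-[2-methyl-3-oxo-5-(prop-1-en-2-yl)cyclohexyl]propanedioate, ring positions 1 and 5 trans, C2 epimers | CC1C(=O)C[C@@H](C(C)=C)C[C@@H]1C(C(=O)OC)C(=O)OC
F2 | step 2 | dimethyl 2-methyl-2-[2-methyl-3-oxo-5-(prop-1-en-2-yl)cyclohexyl]propanedioate, ring positions 1 and 5 trans, C2 epimers | CC1C(=O)C[C@@H](C(C)=C)C[C@@H]1C(C)(C(=O)OC)C(=O)OC
F3 | step 8 | 9(11)-exo-methylene bis-silyl ether C19 methyl ester | C[C@]1(C(=O)OC)[C@H]2CC[C@H](CO[Si](C)(C)C(C)(C)C)C(=C)[C@]2(C)CC[C@H]1O[Si](C)(C)C(C)(C)C
F4 | step 8 | 9α-(hydroxymethyl), 9β-H bis-silyl ether C19 methyl ester | C[C@]1(C(=O)OC)[C@H]2CC[C@H](CO[Si](C)(C)C(C)(C)C)[C@@H](CO)[C@]2(C)CC[C@H]1O[Si](C)(C)C(C)(C)C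
F5 | step 12 | 3-bromo-2-(triisopropylsilyloxy)furan | CC(C)[Si](Oc1occc1Br)(C(C)C)C(C)C
F6 | step 12 | 3-alkyl-2-(triisopropylsilyloxy)furan coupling product (bis-TBS ether, free C19 alcohol) | C[C@]1(CO)[C@H]2CC[C@H](CO[Si](C)(C)C(C)(C)C)[C@@H](CCc3ccoc3O[Si](C(C)C)(C(C)C)C(C)C)[C@]2(C)CC[C@H]1O[Si](C)(C)C(C)(C)C
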